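The side chain on C3′ of ring B, CαH(CH3)–CβH2–ring C, sits ortho to the phenol oxygen on C4′, so O, C4′, C3′, Cα and Cβ can be tied up as a temporary 2-aryl-2,3-dihydrobenzofuran. The route rests on making Cα–Cβ by enantioselective rhodium-carbene insertion into a benzylic C–H bond of an aryl 4-(benzyloxy)benzyl ether: one operation closes that ring, forms the only C–C bond of the side chain and sets Cα. The precursor is the aryldiazoacetate 4, carrying the benzyl ether ortho to the diazo carbon. Later the ester becomes the Cα methyl, hydrogenolysis unties the ring, and a Friedel–Crafts union with a lactol acetate installs the oxolane para to the oxygen.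

Key step: step 3

Labels: ring A is the 4-hydroxyphenyl group on the oxolane, ring B the central phenol ring (C1′ bears the oxolane, C3′ the side chain, C4′ the hydroxyl), ring C the 4-hydroxyphenyl group at the end of the side chain. The oxolane is 2,3-trans, 3,4-cis, 4,5-trans.

Assumption: the S-configured catalyst in step 3 is taken to give the (2R,3S) ester; if the sense of induction proves opposite, the mirror-image catalyst is used and nothing else changes. In step 10 the ligand enantiomer that gives the (2R,3S) keto acid is chosen by trial.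

Step 1
Reactants: 1 methyl 2-(2-hydroxyphenyl)acetate; 2 4-(benzyloxy)benzyl chloride
Product: 3 methyl 2-[2-[[4-(benzyloxy)phenyl]methoxy]phenyl]acetate
Conditions: K2CO3, NaI (cat.), DMF, rt
Reagents that add atoms: none
Why: Williamson etherification, in which the phenoxide displaces the reactive benzylic chloride at room temperature, mild enough to keep 1 from lactonising; no stereocentre is involved.

Step 2
Reactants: 3 methyl 2-[2-[[4-(benzyloxy)phenyl]methoxy]phenyl]acetate
Product: 4 methyl 2-diazo-2-[2-[[4-(benzyloxy)phenyl]methoxy]phenyl]acetate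
Conditions: 4-acetamidobenzenesulfonyl azide, DBU, MeCN, 0 °C to rt
Reagents that add atoms: 4-acetamidobenzenesulfonyl azide, CC(=O)Nc1ccc(cc1)S(=O)(=O)N=[N+]=[N-]
Why: Regitz diazo transfer, in which the DBU-generated arylacetate enolate attacks the sulfonyl azide and expels the sulfonamide, a standard entry to aryldiazoacetates.

Step 3
Reactants: 4 methyl 2-diazo-2-[2-[[4-(benzyloxy)phenyl]methoxy]phenyl]acetate
Product: 5 methyl (2R,3S)-2-[4-(benzyloxy)phenyl]-2,3-dihydro-1-benzofuran-3-carboxylate (cis)
Conditions: Rh2(S-PTTL)4 [dirhodium tetrakis(N-phthaloyl-(S)-tert-leucinate)] (1 mol %), toluene, −78 °C, slow addition of 4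
Reagents that add atoms: none
Why: Loss of N2 from 4 on the dirhodium tetracarboxylate (divalent rhodium) gives an electrophilic donor/acceptor rhodium carbene, which inserts into one benzylic C–H bond of the ortho OCH2Ar group through a concerted but asynchronous three-centre transition state with hydride-transfer character, forming the Cα–Cβ bond. The closest known reaction type is the dirhodium-carboxylate-catalysed enantioselective intramolecular C–H insertion of ortho-(benzyloxy)aryl diazoacetates, which gives cis-2-aryl-2,3-dihydrobenzofuran-3-carboxylates. The dihydrofuran ring closes in the 1,5-insertion mode, the carbene carbon, two arene carbons, the ether oxygen and the benzylic carbon becoming its five atoms. C3 (the future Cα) is controlled by the chiral N-phthaloyl-tert-leucinate ligands, which differentiate the two enantiotopic benzylic hydrogens and the carbene faces, and the temporary C2 centre should come out cis to the ester because the aryl group on the reacting carbon points away from the ligand wall in the compact transition state. The step needs chemoselectivity for 1,5-insertion over carbene dimerisation, azine formation and attack on the arene rings, together with high enantioselectivity; the C–H bond activated by both the ether oxygen and the electron-rich 4-alkoxyphenyl ring, its ideal five-atom distance, the remoteness of the second OCH2Ph group and slow addition at −78 °C should secure this.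

Step 4
Reactants: 5 methyl (2R,3S)-2-[4-(benzyloxy)phenyl]-2,3-dihydro-1-benzofuran-3-carboxylate
Product: 6 [(2R,3R)-2-[4-(benzyloxy)phenyl]-2,3-dihydro-1-benzofuran-3-yl]methanol (cis)
Conditions: LiAlH4, THF, −40 to 0 °C
Reagents that add atoms: none
Why: Hydride reduction of the ester to the primary alcohol is much faster than enolisation at low temperature, so the cis C3 centre should be kept (the descriptor changes only through priorities), and both ether types are inert.

Step 5
Reactants: 6 [(2R,3R)-2-[4-(benzyloxy)phenyl]-2,3-dihydro-1-benzofuran-3-yl]methanol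
Product: 7 [(2R,3R)-2-[4-(benzyloxy)phenyl]-2,3-dihydro-1-benzofuran-3-yl]methyl 4-methylbenzenesulfonate
Conditions: TsCl, Et3N, DMAP (cat.), CH2Cl2, 0 °C to rt
Reagents that add atoms: 4-methylbenzenesulfonyl chloride, Cc1ccc(cc1)S(Cl)(=O)=O
Why: DMAP-catalysed sulfonylation of the primary alcohol activates it for reduction without touching either stereocentre.

Step 6
Reactants: 7 [(2R,3R)-2-[4-(benzyloxy)phenyl]-2,3-dihydro-1-benzofuran-3-yl]methyl 4-methylbenzenesulfonate
Product: 8 (2R,3S)-2-[4-(benzyloxy)phenyl]-3-methyl-2,3-dihydro-1-benzofuran (cis)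
Conditions: LiEt3BH, THF, 0 °C to rt
Reagents that add atoms: none
Why: SN2 displacement of the primary tosylate by the strongly nucleophilic borohydride, which tolerates β-branching, turns CH2OTs into the Cα methyl group with the ring centres untouched.

Step 7
Reactants: 8 (2R,3S)-2-[4-(benzyloxy)phenyl]-3-methyl-2,3-dihydro-1-benzofuran
Product: 9 2-[(2R)-1-(4-hydroxyphenyl)propan-2-yl]phenol
Conditions: H2 (1 atm), Pd/C, EtOAc/MeOH, AcOH (cat.), rt
Reagents that add atoms: none
Why: Palladium-catalysed hydrogenolysis cleaves both benzylic C–O bonds, the ring O–CH(aryl) bond of the cyclic benzylic aryl ether and the O-benzyl ether, which turns C2 into the Cβ methylene, erases the temporary centre and leaves Cα, which is not at a breaking bond, unchanged.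

Step 8
Reactants: 9 2-[(2R)-1-(4-hydroxyphenyl)propan-2-yl]phenol
Product: 10 1-(benzyloxy)-2-[(2R)-1-[4-(benzyloxy)phenyl]propan-2-yl]benzene
Conditions: BnBr, K2CO3, DMF, rt
Reagents that add atoms: benzyl bromide, BrCc1ccccc1
Why: Williamson benzylation of both phenols blocks O-attack in the union step and leaves the carbon para to the ring B oxygen as the most nucleophilic and least hindered arene position.

Step 9
Reactants: 11 meso-2,3-dimethylsuccinic acid
Product: 12 cis-3,4-dimethyloxolane-2,5-dione (meso anhydride)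
Conditions: AcCl, 50 °C, then evaporation
Reagents that add atoms: none
Why: Cyclodehydration through the mixed anhydride under mild, base-free conditions should give the cis anhydride without epimerising the two methyl-bearing centres.

Step 10
Reactants: 12 cis-3,4-dimethyloxolane-2,5-dione; 13 1-(benzyloxy)-4-bromobenzene
Product: 16 (2R,3S)-4-[4-(benzyloxy)phenyl]-2,3-dimethyl-4-oxobutanoic acid, via 4-(benzyloxy)phenyllithium 14 (not isolated), via [4-(benzyloxy)phenyl]zinc triflate 15 (not isolated)
Conditions: 13, n-BuLi, THF, −78 °C; Zn(OTf)2, −78 °C to rt; then 12, [Rh(cod)Cl]2 (4 mol %), TADDOL-derived N,N-dimethylphosphoramidite (8 mol %, whichever enantiomer gives 16), THF, 50 °C; aq. HCl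
Reagents that add atoms: none
Why: Enantioselective desymmetrising cross-coupling of a meso succinic anhydride with an arylzinc reagent, in which monovalent rhodium adds oxidatively to one enantiotopic acyl C–O bond, zinc transfers the aryl group and reductive elimination gives the ketone, so the ligand's choice of carbonyl fixes the two existing methyl centres as (2R,3S).

Step 11
Reactants: 16 (2R,3S)-4-[4-(benzyloxy)phenyl]-2,3-dimethyl-4-oxobutanoic acid
Product: 18 (3R,4S,5S)-5-[4-(benzyloxy)phenyl]-3,4-dimethyloxolan-2-one, via (2R,3S,4S)-hydroxy acid 17 (not isolated)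
Conditions: LiBH(s-Bu)3 (2.2 equiv), THF, −78 °C; then aq. HCl, rt
Reagents that add atoms: none
Why: Felkin–Anh-controlled reduction of the aryl ketone by the bulky borohydride should give the anti carbinol, so that acid-promoted lactonisation places ring A trans to the neighbouring methyl, and acid equilibration of this benzylic centre favours the same isomer.

Step 12
Reactants: 18 (3R,4S,5S)-5-[4-(benzyloxy)phenyl]-3,4-dimethyloxolan-2-one
Product: 20 (3R,4S,5S)-5-[4-(benzyloxy)phenyl]-3,4-dimethyloxolan-2-yl acetate (anomer mixture), via diisobutylaluminium lactolate 19 (not isolated)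
Conditions: i-Bu2AlH, CH2Cl2, −78 °C; then pyridine, DMAP, Ac2O, −78 to 0 °C
Reagents that add atoms: acetic anhydride, CC(=O)OC(C)=O
Why: One-pot reductive acetylation, in which the aluminium hemiacetal formed at −78 °C is trapped by acetic anhydride before it can open or epimerise at the α-methyl; the new acetal centre is lost in the next step.

Step 13
Reactants: 20 (3R,4S,5S)-5-[4-(benzyloxy)phenyl]-3,4-dimethyloxolan-2-yl acetate (1.3 equiv); 10 1-(benzyloxy)-2-[(2R)-1-[4-(benzyloxy)phenyl]propan-2-yl]benzene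
Product: 21 (2S,3S,4R,5R)-2-[4-(benzyloxy)phenyl]-5-{4-(benzyloxy)-3-[(2R)-1-[4-(benzyloxy)phenyl]propan-2-yl]phenyl}-3,4-dimethyloxolane
Conditions: BF3·OEt2 (0.5 equiv), CH2Cl2, −78 to −20 °C
Reagents that add atoms: none
Why: Friedel–Crafts arylation of the cyclic oxocarbenium ion released from the anomeric acetate, at the ring B carbon para to the benzyloxy group and anti to the neighbouring methyl, with reversible benzylic C–O ionisation expected to funnel any cis isomer to the more stable 2,3-trans-3,4-cis-4,5-trans array.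

Step 14
Reactants: 21 (2S,3S,4R,5R)-2-[4-(benzyloxy)phenyl]-5-{4-(benzyloxy)-3-[(2R)-1-[4-(benzyloxy)phenyl]propan-2-yl]phenyl}-3,4-dimethyloxolane
Product: 22 4-[(2S,3S,4R,5R)-5-{4-hydroxy-3-[(2R)-1-(4-hydroxyphenyl)propan-2-yl]phenyl}-3,4-dimethyloxolan-2-yl]phenol (CNP0232576.1)
Conditions: H2 (1 atm), Pd/C, EtOAc/MeOH, rt, short reaction time
Reagents that add atoms: none
Why: Hydrogenolysis of the three aryl benzyl ethers is much faster than cleavage of the dialkyl benzylic ether bonds of the oxolane, so brief exposure should free the three phenols with all five stereocentres intact.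

Compound list
1 | methyl 2-(2-hydroxyphenyl)acetate | COC(=O)Cc1ccccc1O | starting material
2 | 4-(benzyloxy)benzyl chloride | ClCc1ccc(OCc2ccccc2)cc1 | starting material
3 | methyl 2-[2-[[4-(benzyloxy)phenyl]methoxy]phenyl]acetate | COC(=O)Cc1ccccc1OCc1ccc(OCc2ccccc2)cc1 | intermediate
4 | methyl 2-diazo-2-[2-[[4-(benzyloxy)phenyl]methoxy]phenyl]acetate | COC(=O)C(=[N+]=[N-])c1ccccc1OCc1ccc(OCc2ccccc2)cc1 | intermediate
5 | methyl (2R,3S)-2-[4-(benzyloxy)phenyl]-2,3-dihydro-1-benzofuran-3-carboxylate | COC(=O)[C@H]1c2ccccc2O[C@H]1c1ccc(OCc2ccccc2)cc1 | intermediate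
6 | [(2R,3R)-2-[4-(benzyloxy)phenyl]-2,3-dihydro-1-benzofuran-3-yl]methanol | OC[C@H]1c2ccccc2O[C@H]1c1ccc(OCc2ccccc2)cc1 | intermediate
7 | [(2R,3R)-2-[4-(benzyloxy)phenyl]-2,3-dihydro-1-benzofuran-3-yl]methyl 4-methylbenzenesulfonate | Cc1ccc(cc1)S(=O)(=O)OC[C@H]1c2ccccc2O[C@H]1c1ccc(OCc2ccccc2)cc1 | intermediate
8 | (2R,3S)-2-[4-(benzyloxy)phenyl]-3-methyl-2,3-dihydro-1-benzofuran | C[C@H]1c2ccccc2O[C@H]1c1ccc(OCc2ccccc2)cc1 | intermediate
9 | 2-[(2R)-1-(4-hydroxyphenyl)propan-2-yl]phenol | C[C@H](Cc1ccc(O)cc1)c1ccccc1O | intermediate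
10 | 1-(benzyloxy)-2-[(2R)-1-[4-(benzyloxy)phenyl]propan-2-yl]benzene | C[C@H](Cc1ccc(OCc2ccccc2)cc1)c1ccccc1OCc1ccccc1 | intermediate
11 | meso-2,3-dimethylsuccinic acid | C[C@@H](C(=O)O)[C@H](C)C(=O)O | starting material
12 | cis-3,4-dimethyloxolane-2,5-dione, (3R,4S) | C[C@@H]1[C@H](C)C(=O)OC1=O | intermediate
13 | 1-(benzyloxy)-4-bromobenzene | Brc1ccc(OCc2ccccc2)cc1 | starting material
14 | 4-(benzyloxy)phenyllithium (not isolated) | [Li]c1ccc(OCc2ccccc2)cc1 | intermediate
15 | [4-(benzyloxy)phenyl]zinc trifluoromethanesulfonate (not isolated) | FC(F)(F)S(=O)(=O)O[Zn]c1ccc(OCc2ccccc2)cc1 | intermediate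
16 | (2R,3S)-4-[4-(benzyloxy)phenyl]-2,3-dimethyl-4-oxobutanoic acid | C[C@@H](C(=O)O)[C@H](C)C(=O)c1ccc(OCc2ccccc2)cc1 | intermediate
17 | (2R,3S,4S)-4-[4-(benzyloxy)phenyl]-4-hydroxy-2,3-dimethylbutanoic acid (not isolated) | C[C@@H](C(=O)O)[C@H](C)[C@@H](c1ccc(OCc2ccccc2)cc1)O | intermediate
18 | (3R,4S,5S)-5-[4-(benzyloxy)phenyl]-3,4-dimethyloxolan-2-one | C[C@@H]1[C@H](C)[C@@H](c2ccc(OCc3ccccc3)cc2)OC1=O | intermediate
19 | diisobutylaluminium (3R,4S,5S)-5-[4-(benzyloxy)phenyl]-3,4-dimethyloxolan-2-olate (not isolated) | C[C@@H]1[C@H](C)[C@@H](c2ccc(OCc3ccccc3)cc2)OC1O[Al](CC(C)C)CC(C)C | intermediate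
20 | (3R,4S,5S)-5-[4-(benzyloxy)phenyl]-3,4-dimethyloxolan-2-yl acetate (anomer mixture) | C[C@@H]1[C@H](C)[C@@H](c2ccc(OCc3ccccc3)cc2)OC1OC(C)=O | intermediate
21 | (2S,3S,4R,5R)-2-[4-(benzyloxy)phenyl]-5-{4-(benzyloxy)-3-[(2R)-1-[4-(benzyloxy)phenyl]propan-2-yl]phenyl}-3,4-dimethyloxolane | C[C@@H]1[C@H](C)[C@@H](c2ccc(OCc3ccccc3)cc2)O[C@H]1c1ccc(OCc2ccccc2)c([C@H](C)Cc2ccc(OCc3ccccc3)cc2)c1 | intermediate
22 | 4-[(2S,3S,4R,5R)-5-{4-hydroxy-3-[(2R)-1-(4-hydroxyphenyl)propan-2-yl]phenyl}-3,4-dimethyloxolan-2-yl]phenol | C[C@@H]1[C@H](C)[C@@H](c2ccc(O)cc2)O[C@H]1c1ccc(O)c([C@H](C)Cc2ccc(O)cc2)c1 | target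

Total step count: 14. Longest linear sequence: 10 steps (steps 1 to 8, then 13 and 14); the lactol acetate branch is steps 9 to 12.

Steps most likely to fail

Step 3. The very electron-rich benzylic position may react by a stepwise hydride-transfer path, or the carbene may dimerise, which would erode the cis selectivity and the enantiomeric purity at Cα. The fallback replaces carbene insertion by an auxiliary-controlled enolate alkylation that forms the same Cα–Cβ bond; it sets out from 1 and returns to the route at 10, bypassing steps 2 to 8. Compound 1 is O-benzylated (BnBr, K2CO3, DMF) to methyl 2-[2-(benzyloxy)phenyl]acetate F1 and saponified (LiOH, THF/H2O) to 2-[2-(benzyloxy)phenyl]acetic acid F2. Coupling with (R)-4-benzyl-1,3-oxazolidin-2-one (DCC, DMAP, CH2Cl2) gives (4R)-4-benzyl-3-{2-[2-(benzyloxy)phenyl]acetyl}-1,3-oxazolidin-2-one F3. Its sodium enolate (NaN(SiMe3)2, THF, −78 °C) is alkylated with 2 (NaI) on the face away from the auxiliary benzyl group, which should give (4R)-4-benzyl-3-{(2R)-2-[2-(benzyloxy)phenyl]-3-[4-(benzyloxy)phenyl]propanoyl}-1,3-oxazolidin-2-one F4. LiBH4 (THF, 0 °C) removes the auxiliary reductively to give (2R)-2-[2-(benzyloxy)phenyl]-3-[4-(benzyloxy)phenyl]propan-1-ol F5. Tosylation gives (2R)-2-[2-(benzyloxy)phenyl]-3-[4-(benzyloxy)phenyl]propyl 4-methylbenzenesulfonate F6, and LiEt3BH reduces it to 10.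

Step 13. The mono-alkoxy arene may be too weak a nucleophile for the oxocarbenium ion, attack may occur at a second ring position, or the product may ionise again at a benzylic C–O bond and be arylated twice. The fallback joins the fragments by aryllithium addition to the lactone and ionic reduction; it sets out from 9, uses lactone 18 and returns at 21. Compound 9 is brominated para to the ring B hydroxyl (Bu4NBr3, CH2Cl2/MeOH, rt; ring C has no free para position) to 4-bromo-2-[(2R)-1-(4-hydroxyphenyl)propan-2-yl]phenol F7 and benzylated (BnBr, K2CO3, DMF) to 1-(benzyloxy)-4-bromo-2-[(2R)-1-[4-(benzyloxy)phenyl]propan-2-yl]benzene F8. Bromine–lithium exchange (n-BuLi, THF, −78 °C) gives {4-(benzyloxy)-3-[(2R)-1-[4-(benzyloxy)phenyl]propan-2-yl]phenyl}lithium F9, which adds to 18 to give the cyclic hemiketal (3R,4S,5S)-5-[4-(benzyloxy)phenyl]-2-{4-(benzyloxy)-3-[(2R)-1-[4-(benzyloxy)phenyl]propan-2-yl]phenyl}-3,4-dimethyloxolan-2-ol F10. Et3SiH with BF3·OEt2 (CH2Cl2, −78 °C) reduces its oxocarbenium ion, and if the kinetic hydride adduct is 2,3-cis, continued exposure to BF3·OEt2 should epimerise the benzylic centre to the more stable isomer 21.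

Step 10. Discrimination between the two enantiotopic carbonyl groups may be weak, or transmetalation from the zinc reagent made in the flask may be slow, giving keto acid of low enantiomeric purity that would later appear as a diastereomer of 21. The fallback uses organocatalytic alcoholysis and a thioester ketone synthesis; it sets out from 12 and returns at 18. Methanolysis of 12 with a bis-cinchona alkaloid catalyst ((DHQD)2AQN or its pseudo-enantiomer (DHQ)2AQN, whichever gives this antipode; MeOH, Et2O, −20 °C) gives (2S,3R)-4-methoxy-2,3-dimethyl-4-oxobutanoic acid F11. EtSH, DCC and DMAP convert it into methyl (2R,3S)-4-(ethylsulfanyl)-2,3-dimethyl-4-oxobutanoate F12. Liebeskind–Srogl coupling with 4-(benzyloxy)phenylboronic acid (Pd2(dba)3 as zerovalent palladium source, tri(2-furyl)phosphine, copper thiophene-2-carboxylate with monovalent copper, THF, 50 °C) gives methyl (2R,3S)-4-[4-(benzyloxy)phenyl]-2,3-dimethyl-4-oxobutanoate F13 under neutral conditions. Reduction with LiBH(s-Bu)3 (THF, −78 °C), followed by closure of the alkoxide onto the methyl ester, returns 18.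

Further compounds
F1 | step 3 | methyl 2-[2-(benzyloxy)phenyl]acetate | COC(=O)Cc1ccccc1OCc1ccccc1
F2 | step 3 | 2-[2-(benzyloxy)phenyl]acetic acid | OC(=O)Cc1ccccc1OCc1ccccc1
F3 | step 3 | (4R)-4-benzyl-3-{2-[2-(benzyloxy)phenyl]acetyl}-1,3-oxazolidin-2-one | O=C(Cc1ccccc1OCc1ccccc1)N1[C@H](Cc2ccccc2)COC1=O
F4 | step 3 | (4R)-4-benzyl-3-{(2R)-2-[2-(benzyloxy)phenyl]-3-[4-(benzyloxy)phenyl]propanoyl}-1,3-oxazolidin-2-one | O=C([C@H](Cc1ccc(OCc2ccccc2)cc1)c1ccccc1OCc1ccccc1)N1[C@H](Cc2ccccc2)COC1=O
F5 | step 3 | (2R)-2-[2-(benzyloxy)phenyl]-3-[4-(benzyloxy)phenyl]propan-1-ol | OC[C@H](Cc1ccc(OCc2ccccc2)cc1)c1ccccc1OCc1ccccc1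
F6 | step 3 | (2R)-2-[2-(benzyloxy)phenyl]-3-[4-(benzyloxy)phenyl]propyl 4-methylbenzenesulfonate | Cc1ccc(cc1)S(=O)(=O)OC[C@H](Cc1ccc(OCc2ccccc2)cc1)c1ccccc1OCc1ccccc1
F7 | step 13 | 4-bromo-2-[(2R)-1-(4-hydroxyphenyl)propan-2-yl]phenol | C[C@H](Cc1ccc(O)cc1)c1cc(Br)ccc1O
F8 | step 13 | 1-(benzyloxy)-4-bromo-2-[(2R)-1-[4-(benzyloxy)phenyl]propan-2-yl]benzene | C[C@H](Cc1ccc(OCc2ccccc2)cc1)c1cc(Br)ccc1OCc1ccccc1
F9 | step 13 | {4-(benzyloxy)-3-[(2R)-1-[4-(benzyloxy)phenyl]propan-2-yl]phenyl}lithium | C[C@H](Cc1ccc(OCc2ccccc2)cc1)c1cc([Li])ccc1OCc1ccccc1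
F10 | step 13 | (3R,4S,5S)-5-[4-(benzyloxy)phenyl]-2-{4-(benzyloxy)-3-[(2R)-1-[4-(benzyloxy)phenyl]propan-2-yl]phenyl}-3,4-dimethyloxolan-2-ol | C[C@@H]1[C@H](C)[C@@H](c2ccc(OCc3ccccc3)cc2)OC1(O)c1ccc(OCc2ccccc2)c([C@H](C)Cc2ccc(OCc3ccccc3)cc2)c1
F11 | step 10 | (2S,3R)-4-methoxy-2,3-dimethyl-4-oxobutanoic acid | C[C@@H](C(=O)OC)[C@H](C)C(=O)O
F12 | step 10 | methyl (2R,3S)-4-(ethylsulfanyl)-2,3-dimethyl-4-oxobutanoate | C[C@@H](C(=O)OC)[C@H](C)C(=O)SCC
F13 | step 10 | methyl (2R,3S)-4-[4-(benzyloxy)phenyl]-2,3-dimethyl-4-oxobutanoate | C[C@@H](C(=O)OC)[C@H](C)C(=O)c1ccc(OCc2ccccc2)cc1
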